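**Retrosynthetic overview**
- Chain numbering runs from C1 (benzylic CH2 on catechol ring A) to C7 (benzylic CH2 on 4-hydroxyphenyl ring B). The strategy rests on one feature: the C3 acetate and the C5 hydroxyl are anti across C4, and C1 is benzylic to ring A, so O5 can be tied to C1 for a time.
- Last disconnection (retro-hydrogenolysis): one C1–H is replaced by C1–O5. This gives the all-cis oxane O5–C5–C4–C3–C2–C1, with ring A on C1, OAc on C3 and the arylethyl chain on C5. Its cis C3/C5 relation is the anti relation of the open chain, and because O5 is masked the acetyl group can only sit on O3.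
- Key disconnection (three-component acetoxy-Prins): C1–O5, C1–C2 and C3–OAc are cut together. The pieces are the (R)-homoallylic alcohol (C2–C7 plus ring B), the ring A aldehyde (C1) and acetic acid.
- The alcohol goes back to 3-(4-hydroxyphenyl)propan-1-ol by O-benzylation and an enantioselective iridium-catalysed allylation that forms C4–C5 and sets C5. The aldehyde goes back to 3,4-dihydroxybenzaldehyde capped as its bis(benzyl carbonate).
- Ring order: the oxane is the only ring built. It is closed in the key step and opened again in the last step.

Key step: step 4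

Assumption: the (S)-BINAP-modified iridium catalyst is taken to attack the aldehyde face that gives the (R)-homoallylic alcohol (R here because allyl outranks the arylethyl chain); the configuration is to be confirmed by Mosher ester analysis before the key step, and the antipodal ligand is used if the sense proves opposite.

Step 1
Reactants: 1 3-(4-hydroxyphenyl)propan-1-ol; 2 benzyl bromide
Product: 3 3-[4-(benzyloxy)phenyl]propan-1-ol
Conditions: K2CO3, acetone, reflux
Reagents that add atoms: benzyl bromide, BrCc1ccccc1
Why: Williamson ether synthesis; K2CO3 deprotonates only the phenol and not the primary alcohol, so O-benzylation should be chemoselective, and no stereocentre is involved.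

Step 2
Reactants: 3 3-[4-(benzyloxy)phenyl]propan-1-ol; 4 allyl acetate
Product: 6 (3R)-1-[4-(benzyloxy)phenyl]hex-5-en-3-ol, via 3-[4-(benzyloxy)phenyl]propanal 5 (not isolated)
Conditions: [Ir(cod)Cl]2, (S)-BINAP, 4-chloro-3-nitrobenzoic acid, Cs2CO3 (all catalytic), THF, 100 °C, sealed tube
Reagents that add atoms: allyl acetate, C=CCOC(C)=O
Why: Krische carbonyl allylation by transfer hydrogenation; the cyclometalated iridium C,O-benzoate dehydrogenates 3 to aldehyde 5, the hydride so gained converts allyl acetate into the allyliridium nucleophile, and addition through a closed chair transition state in the pocket of (S)-BINAP should form C4–C5 and set C5 as R, the aryl benzyl ether being inert.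

Step 3
Reactants: 7 3,4-dihydroxybenzaldehyde; 8 benzyl chloroformate
Product: 9 dibenzyl (4-formyl-1,2-phenylene) dicarbonate, that is 3,4-bis[(benzyloxycarbonyl)oxy]benzaldehyde
Conditions: Et3N, DMAP (cat.), CH2Cl2, 0 °C, catechol and base added slowly to excess 8
Reagents that add atoms: benzyl chloroformate, O=C(Cl)OCc1ccccc1
Why: O-acylation of phenols by a chloroformate under nucleophilic catalysis; keeping 8 in excess should cap both phenols before a monocarbonate can close to the cyclic catechol carbonate, and the formyl group is not touched.

Step 4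
Reactants: 6 (3R)-1-[4-(benzyloxy)phenyl]hex-5-en-3-ol; 9 dibenzyl (4-formyl-1,2-phenylene) dicarbonate; 10 acetic acid
Product: 13 (2R,4S,6R)-2-{3,4-bis[(benzyloxycarbonyl)oxy]phenyl}-6-{2-[4-(benzyloxy)phenyl]ethyl}oxan-4-yl acetate (all-cis), via (E)-oxocarbenium ion 11 (not isolated), via 2,6-cis-oxan-4-yl cation 12 (not isolated)
Conditions: BF3·OEt2, AcOH (large excess), CH2Cl2, 0 °C
Reagents that add atoms: acetic acid, CC(=O)O
Why: BF3·OEt2 condenses the C5 hydroxyl of 6 with the formyl carbon of 9 (the future C1) through the hemiacetal to the (E)-oxocarbenium ion 11 and binds the water that is lost; the terminal alkene carbon C2 then adds to C1 and acetic acid 10 traps the secondary cation 12 at C3, so that C1–O5, C1–C2 and C3–OAc arise in one operation. The closest known reaction type is the three-component acetoxy-Prins cyclisation of homoallylic alcohols with aldehydes under BF3·OEt2/AcOH, an established entry to 2,4,6-cis-4-acetoxyoxanes. The single ring, oxane O5–C5–C4–C3–C2–C1, closes 6-endo-trig through a chair transition state. C1 is controlled by the existing C5 centre, which places its arylethyl chain equatorial while the E geometry of 11 places ring A equatorial (2,6-cis, C1 R), and C3 is controlled by the chair cation 12, whose overlap with the ring bonds and the ring oxygen favours equatorial entry of the nucleophile, so the acetate should come in cis to both substituents (oxane C4, S). The step needs the all-cis diastereomer, retention of the C5 configuration and capture by acetate instead of fluoride: the two carbonate groups lower the donor power of ring A, which disfavours benzylic C1–O5 ionisation and fragmentation after a 2-oxonia-Cope shift (the shift itself runs through the same chair and leads back to 12), and the large excess of AcOH at 0 °C favours acetate capture. The benzyl ether and the benzyl carbonates are expected to tolerate BF3·OEt2 at 0 °C for the short time needed.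

Step 5
Reactants: 13 (2R,4S,6R)-2-{3,4-bis[(benzyloxycarbonyl)oxy]phenyl}-6-{2-[4-(benzyloxy)phenyl]ethyl}oxan-4-yl acetate
Product: 15 (3R,5R)-1-(3,4-dihydroxyphenyl)-5-hydroxy-7-(4-hydroxyphenyl)heptan-3-yl acetate (target), via oxane triphenol 14 (not isolated)
Conditions: H2 (5 bar), Pd(OH)2/C, EtOAc–AcOH, 40 °C; filtration and evaporation without any basic wash
Reagents that add atoms: none
Why: Catalytic hydrogenolysis of benzylic C–O bonds; the benzyl ether and both benzyl carbonates (which then lose CO2) should fall first to give 14, whose free para-hydroxyl turns C1–O5 into a 4-hydroxybenzylic ether that is cleaved as in the known opening of 2-aryl cyclic ethers of lignans, while the unactivated C5–O5 and C3–OAc bonds stay, C1 becomes CH2 and the cis C3/C5 relation of the oxane emerges as the anti (3R,5R) pair with the acetyl group on O3 only.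

**Compound list**
1 | 3-(4-hydroxyphenyl)propan-1-ol | OCCCc1ccc(O)cc1 | starting material
2 | benzyl bromide | BrCc1ccccc1 | starting material
3 | 3-[4-(benzyloxy)phenyl]propan-1-ol | OCCCc1ccc(OCc2ccccc2)cc1 | intermediate
4 | allyl acetate | C=CCOC(C)=O | starting material
5 | 3-[4-(benzyloxy)phenyl]propanal | O=CCCc1ccc(OCc2ccccc2)cc1 | intermediate
6 | (3R)-1-[4-(benzyloxy)phenyl]hex-5-en-3-ol | C=CC[C@H](O)CCc1ccc(OCc2ccccc2)cc1 | intermediate
7 | 3,4-dihydroxybenzaldehyde | O=Cc1ccc(O)c(O)c1 | starting material
8 | benzyl chloroformate | O=C(Cl)OCc1ccccc1 | starting material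
9 | dibenzyl (4-formyl-1,2-phenylene) dicarbonate | O=Cc1ccc(OC(=O)OCc2ccccc2)c(OC(=O)OCc2ccccc2)c1 | intermediate
10 | acetic acid | CC(=O)O | starting material
11 | (E)-{3,4-bis[(benzyloxycarbonyl)oxy]benzylidene}{(3R)-1-[4-(benzyloxy)phenyl]hex-5-en-3-yl}oxonium (O5=C1 ion) | C=CC[C@@H](CCc1ccc(OCc2ccccc2)cc1)/[O+]=C/c1ccc(OC(=O)OCc2ccccc2)c(OC(=O)OCc2ccccc2)c1 | intermediate
12 | 2,6-cis-2-{3,4-bis[(benzyloxycarbonyl)oxy]phenyl}-6-{2-[4-(benzyloxy)phenyl]ethyl}oxan-4-ylium (cation at C3, both substituents equatorial, C1 and C5 as in 13) | [CH+]1C[C@@H](CCc2ccc(OCc3ccccc3)cc2)O[C@@H](c2ccc(OC(=O)OCc3ccccc3)c(OC(=O)OCc3ccccc3)c2)C1 | intermediate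
13 | (2R,4S,6R)-2-{3,4-bis[(benzyloxycarbonyl)oxy]phenyl}-6-{2-[4-(benzyloxy)phenyl]ethyl}oxan-4-yl acetate | CC(=O)O[C@H]1C[C@@H](CCc2ccc(OCc3ccccc3)cc2)O[C@@H](c2ccc(OC(=O)OCc3ccccc3)c(OC(=O)OCc3ccccc3)c2)C1 | intermediate
14 | (2R,4S,6R)-2-(3,4-dihydroxyphenyl)-6-[2-(4-hydroxyphenyl)ethyl]oxan-4-yl acetate | CC(=O)O[C@H]1C[C@@H](CCc2ccc(O)cc2)O[C@@H](c2ccc(O)c(O)c2)C1 | intermediate
15 | (3R,5R)-1-(3,4-dihydroxyphenyl)-5-hydroxy-7-(4-hydroxyphenyl)heptan-3-yl acetate | CC(=O)O[C@H](CCc1ccc(O)c(O)c1)C[C@H](O)CCc1ccc(O)cc1 | target

**Total step count:** 5. **Longest linear sequence:** 4 (steps 1, 2, 4, 5); step 3 is a one-step side branch.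

**Steps most likely to fail**

**Risk 1 (step 4).**
- The water of condensation may hydrolyse the ion formed by a 2-oxonia-Cope shift. The two side chains would then be exchanged between alcohol and aldehyde partners, and the C5 configuration would erode.
- Fluoride from BF3 may compete with acetate for the C3 cation, and a benzyl carbonate may be lost to the Lewis acid. Me3SiOAc as fluoride scavenger would address only the fluoride problem.
- The fallback replaces the three-component condensation by a tethered, anhydrous ionisation. It sets out from 6 and rejoins the route at 14.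
- Alcohol 6 is esterified with commercial 3,4-bis(benzyloxy)benzoic acid (EDC·HCl, DMAP, CH2Cl2, Steglich esterification). This gives (3R)-1-[4-(benzyloxy)phenyl]hex-5-en-3-yl 3,4-bis(benzyloxy)benzoate F1.
- Reductive acetylation (i-Bu2AlH, CH2Cl2, −78 °C, then Ac2O, pyridine, DMAP) should give the α-acetoxy ether [3,4-bis(benzyloxy)phenyl]({(3R)-1-[4-(benzyloxy)phenyl]hex-5-en-3-yl}oxy)methyl acetate F2 as both acetal epimers.
- BF3·OEt2/AcOH in hexane–CH2Cl2 at low temperature then generates the O5=C1 ion with neither water nor free aldehyde present. It should close to (2R,4S,6R)-2-[3,4-bis(benzyloxy)phenyl]-6-{2-[4-(benzyloxy)phenyl]ethyl}oxan-4-yl acetate F3.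
- Under the conditions of step 5, F3 loses its three benzyl groups to give 14 in the flask, which then opens to 15.

**Risk 2 (step 5).**
- The hydrogenolysis may stall once the protecting groups have fallen, leaving the ring C1–O5 bond intact.
- Forcing it may bring arene saturation or acetyl migration from O3 to the freed O5.
- The fallback separates deprotection from ring opening and changes the opening from a surface reaction to an ionic one. It sets out from 13 and comes back at 15.
- Mild hydrogenolysis (H2, 1 bar, Pd/C, EtOAc, room temperature) is stopped at 14, which is isolated.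
- Ionic hydrogenation (Et3SiH, BF3·OEt2, MeCN–CH2Cl2, −20 °C) then ionises the 4-hydroxybenzylic C1–O5 bond and delivers hydride to C1. The medium is cold and non-basic, so acetyl migration is disfavoured.
- No compound outside the compound list is made (F0).

**Risk 3 (step 2).**
- The unbranched aliphatic alcohol may convert incompletely, or facial selectivity may be insufficient or of the wrong sense.
- The fallback uses a stoichiometric chiral reagent whose sense is well established at the aldehyde oxidation level. It sets out from 3 and comes back at 6.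
- Alcohol 3 is oxidised (TEMPO cat., PhI(OAc)2, CH2Cl2) and aldehyde 5 is isolated.
- Brown allylation follows, with commercial (−)-Ipc2B(allyl), the reagent derived from (+)-α-pinene, in Et2O at −78 °C, then NaOH/H2O2. With unbranched aliphatic aldehydes this reagent gives the R alcohol.
- No compound outside the compound list is made (F0).

**Further compounds**
F1 | step 4 | (3R)-1-[4-(benzyloxy)phenyl]hex-5-en-3-yl 3,4-bis(benzyloxy)benzoate | C=CC[C@@H](CCc1ccc(OCc2ccccc2)cc1)OC(=O)c1ccc(OCc2ccccc2)c(OCc2ccccc2)c1
F2 | step 4 | [3,4-bis(benzyloxy)phenyl]({(3R)-1-[4-(benzyloxy)phenyl]hex-5-en-3-yl}oxy)methyl acetate (both acetal epimers) | C=CC[C@@H](CCc1ccc(OCc2ccccc2)cc1)OC(OC(C)=O)c1ccc(OCc2ccccc2)c(OCc2ccccc2)c1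
F3 | step 4 | (2R,4S,6R)-2-[3,4-bis(benzyloxy)phenyl]-6-{2-[4-(benzyloxy)phenyl]ethyl}oxan-4-yl acetate | CC(=O)O[C@H]1C[C@@H](CCc2ccc(OCc3ccccc3)cc2)O[C@@H](c2ccc(OCc3ccccc3)c(OCc3ccccc3)c2)C1
F0 | step 5 | none | none
F0 | step 2 | none | none
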